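**Plan**

- Numbering of the core follows 1H-indene: C1 (quaternary, acid side chain), C2, C3=C3a, C4 (CO2H), C5 (bicyclylmethyl), C6, C7 (OH), C7a (angular methyl).
- Retrosynthesis: after ester cleavage, the six-membered ring is cut at C4=C5 (carbonyl-olefination retron of the tetrasubstituted acrylate) and at C7–C7a (carbonyl-ene retron of the homoallylic alcohol HO–C7–C7a–C3a=C3). This is a [3+3] union of a cyclopentenyl α-keto ester with a C5–C6–C7 ylide that carries the oxabicycle.
- Forward order: the cyclopentane fragment (Michael addition, enol triflate methylation, glyoxylate-ene) and the oxabicycle (Birch reduction, gem-dimethylation, CBS reduction, iodoetherification, cross-metathesis) are made separately; the six-membered ring closes last in one flask, then both allyl esters are removed.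
- Stereochemistry: bought (R)-1-phenylethylamine sets C1 and the side-chain methine in one Michael step; C1 then relays to C7a and C7 in the ene closure; one CBS reduction sets the carbinol that fixes both bridgeheads of the oxabicycle.
- Enabling feature: in the six-membered ring the C7 carbinol sits across the quaternary C7a from the C3=C3a alkene, and C4=C5 is the α,β-bond of the unsaturated acid. An aldehyde at C7 and a keto ester at C4 can therefore be engaged in turn by a C5 ylide and by the tetrasubstituted cyclopentene acting as ene.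

Key step: step 16

Assumption: allyl glyoxylate (12) is taken as the commercial hydrate and cracked to the anhydrous aldehyde before use; phenyl crotonate is prepared (step 1) because its commercial supply is uncertain.

Step 1
Reactants: 1 (E)-but-2-enoyl chloride; 2 phenol
Product: 3 phenyl (E)-but-2-enoate
Conditions: Et3N, CH2Cl2, 0 → 25 °C
Reagents that add atoms: none
Why: Acylation of phenol by the acid chloride gives the aryl crotonate, an acceptor activated enough for the uncatalysed enamine Michael addition of step 3.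

Step 2
Reactants: 4 2-methylcyclopentanone (racemic); 5 (R)-1-phenylethylamine
Product: 6 (1R)-N-(2-methylcyclopentylidene)-1-phenylethanamine
Conditions: TsOH (cat.), toluene, reflux, Dean–Stark trap
Reagents that add atoms: none
Why: Azeotropic imine condensation; the racemic α-centre does not matter because the imine equilibrates with its more substituted secondary enamine, which is the species that reacts in step 3.

Step 3
Reactants: 6 (1R)-N-(2-methylcyclopentylidene)-1-phenylethanamine; 3 phenyl (E)-but-2-enoate
Product: 8 phenyl (3R)-3-[(1S)-1-methyl-2-oxocyclopentyl]butanoate, via Michael adduct imine 7 (not isolated)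
Conditions: THF, 25 °C, 5 d; then 10% aq. AcOH, 25 °C
Reagents that add atoms: water, O
Why: Asymmetric Michael addition of a chiral imine through its secondary enamine tautomer (aza-ene-like, with N–H transfer): the acceptor should add to the more substituted α-carbon on the face anti to the phenyl group of the auxiliary, which sets the quaternary centre, and the ester-endo approach of the (E)-crotonate with its methyl group turned away from the ring should set the adjacent methine, before mild acid releases ketone and amine.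

Step 4
Reactants: 8 phenyl (3R)-3-[(1S)-1-methyl-2-oxocyclopentyl]butanoate
Product: 9 prop-2-en-1-yl (3R)-3-[(1S)-1-methyl-2-oxocyclopentyl]butanoate
Conditions: CH2=CHCH2OH, K2CO3 (cat.), 25 °C
Reagents that add atoms: prop-2-en-1-ol, C=CCO
Why: Transesterification of the activated aryl ester installs an allyl ester that survives the route and can be removed at the end under neutral conditions; no stereocentre is touched.

Step 5
Reactants: 9 prop-2-en-1-yl (3R)-3-[(1S)-1-methyl-2-oxocyclopentyl]butanoate
Product: 10 prop-2-en-1-yl (3R)-3-[(1S)-1-methyl-2-{[(trifluoromethyl)sulfonyl]oxy}cyclopent-2-en-1-yl]butanoate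
Conditions: Tf2O, 2,6-di-tert-butyl-4-methylpyridine, CH2Cl2, 0 → 25 °C
Reagents that add atoms: trifluoromethanesulfonic anhydride, O=S(=O)(OS(=O)(=O)C(F)(F)F)C(F)(F)F
Why: O-Sulfonylation of the ketone and proton loss from its only enolisable position (the other α-carbon is quaternary) should give a single enol triflate without a strong base that could touch the ester.

Step 6
Reactants: 10 enol triflate
Product: 11 prop-2-en-1-yl (3R)-3-[(1S)-1,2-dimethylcyclopent-2-en-1-yl]butanoate
Conditions: MeMgBr, Fe(acac)3 (5 mol %), THF/N-methylpyrrolidone, −30 °C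
Reagents that add atoms: methylmagnesium bromide, C[Mg]Br
Why: Iron-catalysed Kumada-type cross-coupling of an alkenyl triflate with a Grignard reagent is fast at low temperature, so the ester should survive while the methyl group is placed on the former carbonyl carbon (the future C7a).

Step 7
Reactants: 11 prop-2-en-1-yl (3R)-3-[(1S)-1,2-dimethylcyclopent-2-en-1-yl]butanoate; 12 prop-2-en-1-yl oxoacetate (allyl glyoxylate)
Product: 13 prop-2-en-1-yl (3R)-3-[(1S)-3-[1-hydroxy-2-oxo-2-(prop-2-en-1-yloxy)ethyl]-1-methyl-2-methylidenecyclopentyl]butanoate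
Conditions: Sc(OTf)3 (10 mol %), CH2Cl2, 0 → 25 °C
Reagents that add atoms: none
Why: Lewis-acid glyoxylate-ene reaction: the aldehyde carbon bonds to the less substituted alkene carbon (the future C3a) and a hydrogen of the vinylic methyl group passes to oxygen, so the oxo-ester unit arrives regiospecifically (the two new centres are mixtures that are erased in step 8).

Step 8
Reactants: 13 ene adduct
Product: 15 prop-2-en-1-yl (3R)-3-{(1S)-1,2-dimethyl-3-[2-oxo-2-(prop-2-en-1-yloxy)acetyl]cyclopent-2-en-1-yl}butanoate, via deconjugated keto ester 14 (not isolated)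
Conditions: Dess–Martin periodinane, NaHCO3, CH2Cl2, 25 °C; then Et3N (cat.), 25 °C
Reagents that add atoms: none
Why: Oxidation of the secondary alcohol gives the α-keto ester, whose acidic ring methine lets a trace of amine move the exocyclic alkene into conjugation as the tetrasubstituted enone.

Step 9
Reactants: 16 1-methoxy-4-(prop-2-en-1-yl)benzene (estragole)
Product: 18 4-(prop-2-en-1-yl)cyclohex-3-en-1-one, via dihydroanisole 17 (not isolated)
Conditions: Li, NH3 (l), t-BuOH, THF, −78 °C; then (CO2H)2, MeOH/H2O, 25 °C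
Reagents that add atoms: water, O
Why: Birch reduction of the anisole ring (the isolated allyl alkene is not reduced) followed by mild hydrolysis of the enol ether should give the β,γ-unsaturated ketone without conjugation.

Step 10
Reactants: 18 4-(prop-2-en-1-yl)cyclohex-3-en-1-one
Product: 19 2,2-dimethyl-4-(prop-2-en-1-yl)cyclohex-3-en-1-one
Conditions: KOt-Bu (2.2 equiv), MeI, t-BuOH/THF, 0 → 25 °C
Reagents that add atoms: iodomethane, CI
Why: The dienolate of the β,γ-unsaturated ketone is alkylated twice at the doubly activated α-carbon between carbonyl and alkene (deconjugative gem-dimethylation), which also blocks conjugation.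

Step 11
Reactants: 19 2,2-dimethyl-4-(prop-2-en-1-yl)cyclohex-3-en-1-one
Product: 20 (1S)-2,2-dimethyl-4-(prop-2-en-1-yl)cyclohex-3-en-1-ol
Conditions: (R)-2-methyl-CBS-oxazaborolidine (10 mol %), catecholborane, toluene, −78 °C
Reagents that add atoms: none
Why: Corey–Bakshi–Shibata reduction: the quaternary α-carbon acts as the large and the methylene as the small substituent, so the (R)-catalyst should give the (S)-alcohol, and catecholborane at low temperature leaves both alkenes alone.

Step 12
Reactants: 20 (1S)-2,2-dimethyl-4-(prop-2-en-1-yl)cyclohex-3-en-1-ol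
Product: 21 (1S,2R,4S)-2-iodo-3,3-dimethyl-1-(prop-2-en-1-yl)-7-oxabicyclo[2.2.1]heptane
Conditions: I2, NaHCO3, MeCN, 0 °C
Reagents that add atoms: iodine, II
Why: Iodoetherification: the iodonium ion of the electron-rich trisubstituted ring alkene is opened at its tertiary carbon by the transannular hydroxyl (anti addition, 5-exo), which closes the 7-oxabicyclo[2.2.1]heptane; the bridge can form on one face only, so the carbinol centre fixes the second bridgehead.

Step 13
Reactants: 21 iodo ether
Product: 22 (1S,4S)-3,3-dimethyl-1-(prop-2-en-1-yl)-7-oxabicyclo[2.2.1]heptane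
Conditions: Bu3SnH, AIBN (cat.), benzene, 80 °C
Reagents that add atoms: none
Why: Radical chain reduction removes the secondary iodide; the β-oxygen does not fragment and the allyl group is too close to the radical for cyclisation.

Step 14
Reactants: 22 (1S,4S)-3,3-dimethyl-1-(prop-2-en-1-yl)-7-oxabicyclo[2.2.1]heptane; 23 (E)-but-2-enal
Product: 24 (2E)-4-[(1S,4S)-3,3-dimethyl-7-oxabicyclo[2.2.1]heptan-1-yl]but-2-enal
Conditions: second-generation Grubbs catalyst (3 mol %), CH2Cl2, 40 °C
Reagents that add atoms: none
Why: Olefin cross-metathesis of a terminal alkene with an α,β-unsaturated aldehyde should give the (E)-enal, which holds C5, C6 and C7 with C7 already at the aldehyde oxidation level.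

Step 15
Reactants: 24 (2E)-4-[(1S,4S)-3,3-dimethyl-7-oxabicyclo[2.2.1]heptan-1-yl]but-2-enal
Product: 25 [3-[(tert-butyldimethylsilyl)oxy]-1-(bicyclylmethyl)prop-2-en-1-yl]triphenylphosphonium trifluoromethanesulfonate (oxabicycle as in 24)
Conditions: PPh3, t-BuMe2SiOTf, THF, 25 °C
Reagents that add atoms: triphenylphosphine, c1ccc(cc1)P(c1ccccc1)c1ccccc1; tert-butyldimethylsilyl trifluoromethanesulfonate, CC(C)(C)[Si](C)(C)OS(=O)(=O)C(F)(F)F
Why: Phosphoniosilylation: conjugate addition of the phosphine to the silyl-activated enal and O-silylation give the β-phosphonio silyl enol ether, in which the future ylide carbon is C5 and the aldehyde stays masked without an acetal (the phosphorus-bearing centre is a mixture that is lost in step 16).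

Step 16
Reactants: 25 phosphonium salt; 15 cyclopentenyl α-keto ester
Product: 29 prop-2-en-1-yl (1S,7R,7aS)-5-{[(1S,4S)-3,3-dimethyl-7-oxabicyclo[2.2.1]heptan-1-yl]methyl}-7-hydroxy-1,7a-dimethyl-1-[(2R)-4-oxo-4-(prop-2-en-1-yloxy)butan-2-yl]-2,6,7,7a-tetrahydro-1H-indene-4-carboxylate, via phosphorus ylide 26 (not isolated), via silyl dienol ether 27 (not isolated), via dienoate aldehyde 28 (not isolated)
Conditions: KN(SiMe3)2, toluene, −78 → 25 °C, then 60 °C; HCl (1 M in Et2O, 1.1 equiv), −78 °C; Me2AlCl (1 M in hexanes, 5 equiv), CH2Cl2, −78 → −20 °C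
Reagents that add atoms: none
Why: Deprotonation of 25 gives the allylic ylide 26, whose phosphorus-bearing carbon adds to the non-enolisable keto group of 15 (Wittig olefination of a ketone, closest precedent the phosphoniosilylation–Wittig β-functionalisation of enals and enones) and forms C4=C5 as the 5-silyloxy-2,4-dienoate 27; the two largest groups (the cyclopentenyl on C4 and the bicyclylmethyl on C5) should avoid each other both in the olefination and in the warmed donor–acceptor diene, so the E isomer with the cyclopentenyl cis to the enol ether arm is expected to prevail. One equivalent of HCl protonates the enol ether at C6 and chloride takes the silyl group, which unmasks the β,γ-unsaturated aldehyde 28 without moving C4=C5. Me2AlCl then promotes a type 2 intramolecular carbonyl-ene reaction (closest precedent: Lewis-acid ene cyclisations of formyl-tethered 1,1-disubstituted and tetrasubstituted alkenes to methylenecyclohexanols), in which the six-membered ring closes by bonding of the aldehyde carbon C7 to the distal alkene carbon C7a while a hydrogen of C3 passes to oxygen, so the new alkene appears at C3=C3a. C7a should be set by attack on the cyclopentene face that carries the C1 methyl group, anti to the branched side chain on the neighbouring quaternary C1, and C7 by the cyclic transition state, in which the oxygen must lie over C3 and therefore anti to the C7a methyl group. The step needs regioselectivity for C7a over C3a (secured by six- against five-membered closure and by the absence of hydrogen on C4, which leaves the C3 hydrogens as the only ones in reach) and chemoselectivity of the ylide for the keto carbonyl over the allyl esters (secured by the far higher electrophilicity of the α-keto ester).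

Step 17
Reactants: 29 bis-allyl ester
Product: 30 (1S,7R,7aS)-1-[(2R)-1-carboxypropan-2-yl]-5-{[(1S,4S)-3,3-dimethyl-7-oxabicyclo[2.2.1]heptan-1-yl]methyl}-7-hydroxy-1,7a-dimethyl-2,6,7,7a-tetrahydro-1H-indene-4-carboxylic acid
Conditions: Pd(PPh3)4 (5 mol %), morpholine, THF, 25 °C
Reagents that add atoms: none
Why: Palladium-catalysed allyl transfer to the amine (Tsuji–Trost deallylation) should free both acids under neutral conditions, which avoids saponification of the hindered unsaturated ester, whose γ-methylene next to the strained ether makes it base-sensitive.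

**Compound list**

1 | (E)-but-2-enoyl chloride | C/C=C/C(=O)Cl | starting material
2 | phenol | Oc1ccccc1 | starting material
3 | phenyl (E)-but-2-enoate | C/C=C/C(=O)Oc1ccccc1 | intermediate
4 | 2-methylcyclopentanone (racemic) | CC1CCCC1=O | starting material
5 | (R)-1-phenylethylamine | C[C@@H](N)c1ccccc1 | starting material
6 | (1R)-N-(2-methylcyclopentylidene)-1-phenylethanamine (mixture at ring C2 and C=N) | CC1CCCC1=N[C@H](C)c1ccccc1 | intermediate
7 | phenyl (3R)-3-[(1S)-1-methyl-2-{[(1R)-1-phenylethyl]imino}cyclopentyl]butanoate | C[C@H](CC(=O)Oc1ccccc1)[C@]2(C)CCCC2=N[C@H](C)c3ccccc3 | intermediate (not isolated)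
8 | phenyl (3R)-3-[(1S)-1-methyl-2-oxocyclopentyl]butanoate | C[C@H](CC(=O)Oc1ccccc1)[C@]2(C)CCCC2=O | intermediate
9 | prop-2-en-1-yl (3R)-3-[(1S)-1-methyl-2-oxocyclopentyl]butanoate | C[C@H](CC(=O)OCC=C)[C@]1(C)CCCC1=O | intermediate
10 | prop-2-en-1-yl (3R)-3-[(1S)-1-methyl-2-{[(trifluoromethyl)sulfonyl]oxy}cyclopent-2-en-1-yl]butanoate | C[C@H](CC(=O)OCC=C)[C@]1(C)CCC=C1OS(=O)(=O)C(F)(F)F | intermediate
11 | prop-2-en-1-yl (3R)-3-[(1S)-1,2-dimethylcyclopent-2-en-1-yl]butanoate | C[C@H](CC(=O)OCC=C)[C@]1(C)CCC=C1C | intermediate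
12 | prop-2-en-1-yl oxoacetate (allyl glyoxylate) | O=CC(=O)OCC=C | starting material
13 | prop-2-en-1-yl (3R)-3-[(1S)-3-[1-hydroxy-2-oxo-2-(prop-2-en-1-yloxy)ethyl]-1-methyl-2-methylidenecyclopentyl]butanoate (mixture at the two new centres) | C[C@H](CC(=O)OCC=C)[C@]1(C)CCC(C(O)C(=O)OCC=C)C1=C | intermediate
14 | prop-2-en-1-yl (3R)-3-{(1S)-1-methyl-2-methylidene-3-[2-oxo-2-(prop-2-en-1-yloxy)acetyl]cyclopentyl}butanoate | C[C@H](CC(=O)OCC=C)[C@]1(C)CCC(C(=O)C(=O)OCC=C)C1=C | intermediate (not isolated)
15 | prop-2-en-1-yl (3R)-3-{(1S)-1,2-dimethyl-3-[2-oxo-2-(prop-2-en-1-yloxy)acetyl]cyclopent-2-en-1-yl}butanoate | C[C@H](CC(=O)OCC=C)[C@]1(C)CCC(C(=O)C(=O)OCC=C)=C1C | intermediate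
16 | 1-methoxy-4-(prop-2-en-1-yl)benzene (estragole) | C=CCc1ccc(OC)cc1 | starting material
17 | 1-methoxy-4-(prop-2-en-1-yl)cyclohexa-1,4-diene | COC1=CCC(CC=C)=CC1 | intermediate (not isolated)
18 | 4-(prop-2-en-1-yl)cyclohex-3-en-1-one | C=CCC1=CCC(=O)CC1 | intermediate
19 | 2,2-dimethyl-4-(prop-2-en-1-yl)cyclohex-3-en-1-one | C=CCC1=CC(C)(C)C(=O)CC1 | intermediate
20 | (1S)-2,2-dimethyl-4-(prop-2-en-1-yl)cyclohex-3-en-1-ol | C=CCC1=CC(C)(C)[C@@H](O)CC1 | intermediate
21 | (1S,2R,4S)-2-iodo-3,3-dimethyl-1-(prop-2-en-1-yl)-7-oxabicyclo[2.2.1]heptane (iodine anti to the oxygen bridge) | C=CC[C@]12CC[C@H](O1)C(C)(C)[C@H]2I | intermediate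
22 | (1S,4S)-3,3-dimethyl-1-(prop-2-en-1-yl)-7-oxabicyclo[2.2.1]heptane | C=CC[C@]12CC[C@H](O1)C(C)(C)C2 | intermediate
23 | (E)-but-2-enal (crotonaldehyde) | C/C=C/C=O | starting material
24 | (2E)-4-[(1S,4S)-3,3-dimethyl-7-oxabicyclo[2.2.1]heptan-1-yl]but-2-enal | O=C/C=C/C[C@]12CC[C@H](O1)C(C)(C)C2 | intermediate
25 | [3-[(tert-butyldimethylsilyl)oxy]-1-(bicyclylmethyl)prop-2-en-1-yl]triphenylphosphonium trifluoromethanesulfonate, oxabicycle as in 24 (mixture at the phosphorus-bearing carbon and the enol ether) | CC(C)(C)[Si](C)(C)OC=CC(C[C@]12CC[C@H](O1)C(C)(C)C2)[P+](c3ccccc3)(c4ccccc4)c5ccccc5.[O-]S(=O)(=O)C(F)(F)F | intermediate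
26 | ylide of 25: [3-[(tert-butyldimethylsilyl)oxy]-1-(bicyclylmethyl)prop-2-en-1-ylidene]triphenylphosphorane | CC(C)(C)[Si](C)(C)OC=CC(C[C@]12CC[C@H](O1)C(C)(C)C2)=P(c3ccccc3)(c4ccccc4)c5ccccc5 | intermediate (not isolated)
27 | prop-2-en-1-yl (3R)-3-[(1S)-3-{(1E)-4-[(tert-butyldimethylsilyl)oxy]-2-{[(1S,4S)-3,3-dimethyl-7-oxabicyclo[2.2.1]heptan-1-yl]methyl}-1-[(prop-2-en-1-yloxy)carbonyl]buta-1,3-dien-1-yl}-1,2-dimethylcyclopent-2-en-1-yl]butanoate (enol ether geometry open) | C[C@H](CC(=O)OCC=C)[C@]1(C)CCC(=C1C)/C(C(=O)OCC=C)=C(\C=CO[Si](C)(C)C(C)(C)C)C[C@]23CC[C@H](O2)C(C)(C)C3 | intermediate (not isolated)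
28 | prop-2-en-1-yl (3R)-3-[(1S)-3-{(1E)-2-{[(1S,4S)-3,3-dimethyl-7-oxabicyclo[2.2.1]heptan-1-yl]methyl}-4-oxo-1-[(prop-2-en-1-yloxy)carbonyl]but-1-en-1-yl}-1,2-dimethylcyclopent-2-en-1-yl]butanoate | C[C@H](CC(=O)OCC=C)[C@]1(C)CCC(=C1C)/C(C(=O)OCC=C)=C(\CC=O)C[C@]23CC[C@H](O2)C(C)(C)C3 | intermediate (not isolated)
29 | prop-2-en-1-yl (1S,7R,7aS)-5-{[(1S,4S)-3,3-dimethyl-7-oxabicyclo[2.2.1]heptan-1-yl]methyl}-7-hydroxy-1,7a-dimethyl-1-[(2R)-4-oxo-4-(prop-2-en-1-yloxy)butan-2-yl]-2,6,7,7a-tetrahydro-1H-indene-4-carboxylate | C[C@H](CC(=O)OCC=C)[C@]1(C)CC=C2C(C(=O)OCC=C)=C(C[C@]34CC[C@H](O3)C(C)(C)C4)C[C@@H](O)[C@]21C | intermediate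
30 | (1S,7R,7aS)-1-[(2R)-1-carboxypropan-2-yl]-5-{[(1S,4S)-3,3-dimethyl-7-oxabicyclo[2.2.1]heptan-1-yl]methyl}-7-hydroxy-1,7a-dimethyl-2,6,7,7a-tetrahydro-1H-indene-4-carboxylic acid | C[C@H](CC(=O)O)[C@]1(C)CC=C2C(C(=O)O)=C(C[C@]34CC[C@H](O3)C(C)(C)C4)C[C@@H](O)[C@]21C | target

**Step count and risks**

Total steps: 17. Longest linear sequence: 9 steps (steps 2–8, 16 and 17; the branch of steps 9–15 with 16 and 17 is equally long).

Steps most likely to fail:

1. Step 16. The ylide may add only slowly to the crowded keto carbonyl or may act as a base toward the vinylogous methyl group of 15. Geometric control at C4=C5 may also be incomplete, and only the E isomer can close the ring.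
   Fallback (sets out from 24 and 15, returns at 29): an N-heterocyclic-carbene-catalysed homoenolate addition of enal 24 to the keto group of 15 (1,3-dimesitylimidazolium chloride, DBU, THF) would join C4 and C5 as a single bond in the γ-lactone prop-2-en-1-yl 2-(cyclopentenyl)-3-(bicyclylmethyl)-5-oxooxolane-2-carboxylate F1. Reduction with i-Bu2AlH at −78 °C would give the lactol F2. Me2AlCl would open the lactol and run the same type 2 ene closure to the C4-hydroxy compound F3. Martin sulfurane would then remove the tertiary hydroxyl together with the only β-hydrogen available (on C5), which places C4=C5 inside the ring and gives 29 with no question of alkene geometry.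

2. Step 3. Addition of the hindered secondary enamine to a β-substituted acceptor may be slow, and control at the side-chain methine may erode.
   Fallback (sets out from 4, returns at 9): 4 would be converted (Me3SiCl, NaI, Et3N) into its more substituted silyl enol ether 2-methyl-1-(trimethylsilyloxy)cyclopent-1-ene F4. A Mukaiyama–Michael addition to 3-[(E)-but-2-enoyl]oxazolidin-2-one under [Cu(t-Bu-box)](SbF6)2, with the ligand antipode chosen for the (3R) centre, would give the imide 3-{(3R)-3-[(1S)-1-methyl-2-oxocyclopentyl]butanoyl}oxazolidin-2-one F5. Treatment with LiOCH2CH=CH2 would then give 9.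

3. Step 12. Iodine may attack the terminal alkene, and closure of the strained oxygen bridge may be incomplete.
   Fallback (sets out from 20, returns at 22): Brønsted-acid hydroalkoxylation (camphorsulfonic acid, CH2Cl2, 25 °C) would protonate only the trisubstituted ring alkene and let the hydroxyl trap the tertiary cation, giving 22 directly; this fallback makes no compound outside the list (F0).

Further compounds
F1 | step 16 | prop-2-en-1-yl 2-{(3S)-2,3-dimethyl-3-[(2R)-4-oxo-4-(prop-2-en-1-yloxy)butan-2-yl]cyclopent-1-en-1-yl}-3-{[(1S,4S)-3,3-dimethyl-7-oxabicyclo[2.2.1]heptan-1-yl]methyl}-5-oxooxolane-2-carboxylate (mixture at the two lactone centres) | C[C@H](CC(=O)OCC=C)[C@]1(C)CCC(=C1C)C5(C(=O)OCC=C)OC(=O)CC5C[C@]23CC[C@H](O2)C(C)(C)C3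
F2 | step 16 | lactol of F1 (5-hydroxyoxolane in place of the 5-oxooxolane) | C[C@H](CC(=O)OCC=C)[C@]1(C)CCC(=C1C)C5(C(=O)OCC=C)OC(O)CC5C[C@]23CC[C@H](O2)C(C)(C)C3
F3 | step 16 | prop-2-en-1-yl (1S,7R,7aS)-5-{[(1S,4S)-3,3-dimethyl-7-oxabicyclo[2.2.1]heptan-1-yl]methyl}-4,7-dihydroxy-1,7a-dimethyl-1-[(2R)-4-oxo-4-(prop-2-en-1-yloxy)butan-2-yl]-2,4,5,6,7,7a-hexahydro-1H-indene-4-carboxylate (mixture at C4 and C5) | C[C@H](CC(=O)OCC=C)[C@]1(C)CC=C2C(O)(C(=O)OCC=C)C(C[C@]34CC[C@H](O3)C(C)(C)C4)C[C@@H](O)[C@]21C
F4 | step 3 | 2-methyl-1-(trimethylsilyloxy)cyclopent-1-ene | CC1=C(O[Si](C)(C)C)CCC1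
F5 | step 3 | 3-{(3R)-3-[(1S)-1-methyl-2-oxocyclopentyl]butanoyl}oxazolidin-2-one | C[C@H](CC(=O)N1CCOC1=O)[C@]2(C)CCCC2=O
F0 | step 12 | none | none
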